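Slowness told me less than I wished: when the south flask, in which free enzyme turns substrate into target, went flat, it did not say why.

the same everywhere: free enzyme 1.2 µM
- south: substrate 0.20 M; temperature 40 °C; the very flask that is asked about, followed so far
- north: substrate 0.10 M; temperature 25 °C; run made earlier
- flask: substrate 0.20 M; temperature 40 °C; time 2.5 d

| run | time / h | target / % |
|---|---|---|
| south | 6.00 | 50.6 |
| south | 15.0 | 45.5 |
| south | 30.0 | 44.7 |
| south | 50.0 | 45.1 |
| north | 0.833 | 51.7 |
| north | 2.00 | 77.9 |
| north | 4.00 | 76.3 |
| north | 6.00 | 69.4 |

(readings scatter by 0.3 percentage points)

- eta: at 2.5 d add free enzyme, 50.0% of the amount charged, then wait 2.5 d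
- alpha: at 2.5 d take out 90% of the target then present, then wait 2.5 d
- zeta: change nothing and wait 2.5 d more
- theta: at 2.5 d raise the temperature by 15 K, then wait 2.5 d

* target, in percent of the substrate first charged, at 2.5 d
* the option that brings most further target ("none" if no option brings more than 2 percentage points) (eta / alpha / zeta / theta / none)
* target present, with what was taken out counted in, in percent of the substrate first charged, after alpha
* target present, with what was taken out counted in, in percent of the substrate first charged, after zeta

- target taken out counts as made
- the earlier runs were read with a standard deviation of 0.3 percentage points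
- additions bring no volume worth counting

The bench rule says that a curve gone flat has finished, and I applied it. The last two south readings differed by 0.4 percentage points against a scatter of 0.3 points, so I took their mean, 44.9%, as the equilibrium share f, the part of the material left in this flask at 40 °C that ends up as target. The target had overshot f and come back, which I read as kinetic giving way to thermodynamic control.

I took the relaxation time τ from the excess of the first two south readings over f, roughly, as the second excess lies near the scatter:

τ = 9.00 h / ln(5.7 points / 0.6 points) = 4.00 h

τ is much shorter than the wait of 2.5 d, which comes to 15.0 τ, so I expected f at that time and no gain from waiting.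

The rule stops where the enzyme lives no longer than τ: a flask that has lost its enzyme stands flat too. Its half-life would then be about 2.77 h, and I had no reading against that at 40 °C. The north run, colder and with less substrate, was still falling at 6.00 h, which showed working enzyme there but not at 40 °C. I committed to equilibrium all the same, weakly.

Alpha then banks a share x of the target, here 90%, and f acts again on the remaining material:

banked = 40.4%, material left = 59.6%

total = 40.4% + 44.9% × 59.6% = 67.2%

The forecast gave 45% now, alpha as best, 67% after alpha and 45% after zeta: “Waiting, adding enzyme or heating gains nothing.”

The flask gave 44.7% at 2.5 d, alpha as best, 66.9% after alpha against my 67.2%, and 44.7% after zeta.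

    2 complex → spent catalyst (k = 432 /M/min, Ea = 51.0 kJ/mol)
    target + free enzyme ⇌ isomer of the product + free enzyme, rate k2*[free enzyme]*[target] forward; the back reaction follows from the equilibrium constant (K = 0.750, k = 2730 /M/min, Ea = 43.0 kJ/mol, ΔH = −50.0 kJ/mol)
    complex ⇌ free enzyme + target (K = 0.190 M, k = 8540 /min, Ea = 71.0 kJ/mol, ΔH = −31.0 kJ/mol)
    substrate + free enzyme ⇌ complex (K = 10.8 /M, k = 78700 /M/min, Ea = 39.0 kJ/mol, ΔH = −57.0 kJ/mol)
    free enzyme → unfolded enzyme (k = 7.99 × 10⁻⁵ /min, Ea = 204 kJ/mol)
    (constants at 40 °C)

After 60.0 h the flask still held 40.9% of its catalyst as free enzyme and 19.2% as complex, so it stood flat with working enzyme. The neighbour flask read at 4.0 d gave 44.7%, within 0.3 points of f, with free enzyme down to 32.2%. Target stands near f in part through the backward run from isomer of the product to target: the run without that backward run stood at 0.230% instead of 44.7% at 2.5 d.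

All runs were computed for an exercise.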